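**Overview**

- Retrosynthesis: the 5‑OH is masked as a methyl ether and freed last. Ring C is cut at O1–C2, the chain at C4–C4a (aryl ketone) and at C2–C1' (benzyl–aryl bond), and the side chain at C8–prenyl.
- Forward: a bought guaiacyl bromide (ring B) is joined to a three‑carbon glycidate unit (C2–C1'). Bought 5‑methoxyresorcinol (ring A) is prenylated and then acylated by that unit (C4–C4a). Ring C is closed last through O1–C2.
- Stereochemistry: C3 (R) is bought with methyl (R)‑glycidate, and no bond at it is made or broken afterwards. C2 (R) is set in the ring closure, trans to the C3 hydroxyl, by 1,2‑induction and by equilibration through the quinone methide.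
- Enabling feature: C2 is a benzylic carbon para to the free 4'‑OH of guaiacyl ring B and bonded to O1 of ring C. The O1–C2 bond can therefore come from a para‑quinone methide of ring B trapped by the ring A phenol, and only C3 has to be brought in as a stereocenter.

Key step: step 9

Remark: the target SMILES encodes the (2R,3R), 2,3‑trans dihydroflavonol. Flavonoid numbering (O1, C2, C3, C4, C4a, C5 to C8, C8a, primed numbers for ring B) is used throughout, also for the atoms of open‑chain precursors.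

**Route**

Step 1
Reactants: 1 5‑methoxyresorcinol
Product: 2 1‑methoxy‑3,5‑bis(methoxymethoxy)benzene
Conditions: NaH, MOMCl, DMF, 0 °C to rt
Reagents that add atoms: chloromethyl methyl ether (MOMCl), COCCl
Why: Williamson‑type O‑alkylation of both phenoxides by the reactive α‑chloro ether gives the bis‑MOM ether, whose acetal oxygens later direct the ortho‑metalations.

Step 2
Reactants: 2 1‑methoxy‑3,5‑bis(methoxymethoxy)benzene; 3 prenyl bromide (1‑bromo‑3‑methylbut‑2‑ene)
Product: 5 5‑methoxy‑1,3‑bis(methoxymethoxy)‑2‑(3‑methylbut‑2‑en‑1‑yl)benzene, via aryllithium 4 (not isolated)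
Conditions: n‑BuLi, THF, 0 °C to rt; then CuI (10 mol %), 3, −78 °C to rt
Reagents that add atoms: none
Why: Directed ortho‑metalation should take place at the carbon flanked by the two OMOM groups, which bind lithium better than the methoxy group, and copper‑catalysed allylic substitution at the primary carbon of the bromide then gives the linear prenyl arene.

Step 3
Reactants: 6 4‑bromo‑2‑methoxyphenol
Product: 7 4‑bromo‑2‑methoxy‑1‑(methoxymethoxy)benzene
Conditions: NaH, MOMCl, DMF, 0 °C to rt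
Reagents that add atoms: chloromethyl methyl ether (MOMCl), COCCl
Why: Williamson‑type O‑alkylation masks the ring B phenol as a MOM ether that tolerates Grignard formation and is removed later together with the ring A acetals.

Step 4
Reactants: 7 4‑bromo‑2‑methoxy‑1‑(methoxymethoxy)benzene; 9 methyl (R)‑glycidate
Product: 10 methyl (2R)‑2‑hydroxy‑3‑[3‑methoxy‑4‑(methoxymethoxy)phenyl]propanoate, via Grignard reagent 8 (not isolated)
Conditions: Mg, I2 (cat.), THF, reflux; then slow addition to 9 and CuI (10 mol %), THF, −40 to −20 °C; aq. NH4Cl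
Reagents that add atoms: none
Why: Copper‑catalysed epoxide opening by the aryl Grignard reagent occurs at the unsubstituted CH2 (SN2), the ester being spared at low temperature, and because no bond at the carbinol carbon is touched the (R) configuration of 9 becomes C3 of the target.

Step 5
Reactants: 10 methyl (2R)‑2‑hydroxy‑3‑[3‑methoxy‑4‑(methoxymethoxy)phenyl]propanoate
Product: 11 methyl (2R)‑2‑[(tert‑butyldimethylsilyl)oxy]‑3‑[3‑methoxy‑4‑(methoxymethoxy)phenyl]propanoate
Conditions: TBSCl, imidazole, DMF, rt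
Reagents that add atoms: tert‑butyldimethylsilyl chloride (TBSCl), CC(C)(C)[Si](C)(C)Cl
Why: Imidazole‑promoted silylation of the secondary alcohol leaves the stereocenter untouched and removes the acidic OH before the organometallic steps.

Step 6
Reactants: 11 methyl (2R)‑2‑[(tert‑butyldimethylsilyl)oxy]‑3‑[3‑methoxy‑4‑(methoxymethoxy)phenyl]propanoate
Product: 12 (2R)‑2‑[(tert‑butyldimethylsilyl)oxy]‑N‑methoxy‑3‑[3‑methoxy‑4‑(methoxymethoxy)phenyl]‑N‑methylpropanamide
Conditions: MeNHOMe·HCl, i‑PrMgCl, THF, −20 to 0 °C; aq. NH4Cl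
Reagents that add atoms: N,O‑dimethylhydroxylamine hydrochloride, CNOC.Cl
Why: Aminolysis of the ester by the chloromagnesium amide of N,O‑dimethylhydroxylamine (Weinreb amide formation) runs at low temperature, where an α‑silyloxy ester should not epimerise.

Step 7
Reactants: 5 5‑methoxy‑1,3‑bis(methoxymethoxy)‑2‑(3‑methylbut‑2‑en‑1‑yl)benzene; 12 (2R)‑2‑[(tert‑butyldimethylsilyl)oxy]‑N‑methoxy‑3‑[3‑methoxy‑4‑(methoxymethoxy)phenyl]‑N‑methylpropanamide
Product: 14 (2R)‑2‑[(tert‑butyldimethylsilyl)oxy]‑1‑[6‑methoxy‑2,4‑bis(methoxymethoxy)‑3‑(3‑methylbut‑2‑en‑1‑yl)phenyl]‑3‑[3‑methoxy‑4‑(methoxymethoxy)phenyl]propan‑1‑one, via aryllithium 13 (not isolated)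
Conditions: n‑BuLi, TMEDA, THF, −20 to 0 °C; then 12, −78 to −20 °C; aq. NH4Cl
Reagents that add atoms: none
Why: The only ring hydrogens of 5 are two equivalent ones between OMe and OMOM, so directed ortho‑metalation is regiochemically unambiguous, and the Weinreb ketone synthesis stops at the ketone because the chelated tetrahedral intermediate lasts until work‑up, which also shields the α‑stereocenter from enolisation.

Step 8
Reactants: 14 the fully protected (R)‑α‑silyloxy ketone
Product: 15 (2R)‑1‑[2,4‑dihydroxy‑6‑methoxy‑3‑(3‑methylbut‑2‑en‑1‑yl)phenyl]‑2‑hydroxy‑3‑(4‑hydroxy‑3‑methoxyphenyl)propan‑1‑one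
Conditions: HCl (1 M) in MeOH, rt
Reagents that add atoms: none
Why: Acid‑catalysed acetal exchange with methanol removes the three aryl MOM ethers and methanolysis removes the secondary silyl ether, while the two methyl ethers, the prenyl group and C3 (no bond broken there) should withstand dilute methanolic acid at room temperature.

Step 9
Reactants: 15 (2R)‑1‑[2,4‑dihydroxy‑6‑methoxy‑3‑(3‑methylbut‑2‑en‑1‑yl)phenyl]‑2‑hydroxy‑3‑(4‑hydroxy‑3‑methoxyphenyl)propan‑1‑one
Product: 17 (2R,3R)‑3,7‑dihydroxy‑2‑(4‑hydroxy‑3‑methoxyphenyl)‑5‑methoxy‑8‑(3‑methylbut‑2‑en‑1‑yl)‑2,3‑dihydro‑4H‑chromen‑4‑one, via para‑quinone methide 16 (not isolated)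
Conditions: Ag2O (2 equiv), CH2Cl2, rt, dark
Reagents that add atoms: none
Why: Proposed new method: Ag2O should remove two electrons and two protons from the guaiacyl phenol of 15, the most easily oxidised phenol because the ring A hydroxyls are deactivated by the aryl ketone, turning the benzylic CH2 into the exocyclic carbon of para‑quinone methide 16; the ring A hydroxyl ortho to the ketone then adds to that carbon and ring B rearomatises. The closest known reaction types are the Ag2O or DDQ oxidation of 4‑alkyl‑2‑methoxyphenols to para‑quinone methides that are captured intramolecularly by a phenol to give chromans and flavans, and the DDQ cyclisation of 2'‑hydroxydihydrochalcones to flavanones; closing an α‑hydroxy dihydrochalcone to a dihydroflavonol this way is new. Ring C closes by a 6‑exo‑trig oxa‑1,6‑addition that forms the O1–C2 bond. The new stereocenter C2 is governed by the C3 carbinol through a chair‑like transition state with the aryl group and the C3–OH both equatorial, giving the 2,3‑trans (2R,3R) isomer, and since the free 4'‑OH allows the ring to reopen to 16, any cis isomer should drain to the more stable trans product. The step needs 8‑prenyl regiochemistry, secured because the other ortho oxygen is methylated and only the hydroxyl next to the prenyl group can close, and it needs C3 to stay intact, for which neutral aprotic conditions are chosen to disfavour tautomerisation of 16 through the acidic C3–H to the α‑hydroxychalcone. Ag2O is preferred to DDQ because DDQ tends to turn ortho‑prenyl phenols into chromenes.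

Step 10
Reactants: 17 (2R,3R)‑3,7‑dihydroxy‑2‑(4‑hydroxy‑3‑methoxyphenyl)‑5‑methoxy‑8‑(3‑methylbut‑2‑en‑1‑yl)‑2,3‑dihydro‑4H‑chromen‑4‑one
Product: 18 (2R,3R)‑3,5,7‑trihydroxy‑2‑(4‑hydroxy‑3‑methoxyphenyl)‑8‑(3‑methylbut‑2‑en‑1‑yl)‑2,3‑dihydro‑4H‑chromen‑4‑one (target)
Conditions: MgI2·OEt2 (excess), THF, reflux; dilute aq. HCl
Reagents that add atoms: none
Why: Magnesium chelated between the C4 carbonyl and the peri 5‑methoxy oxygen activates only that methyl group for SN2 attack by iodide (chelation‑assisted ether cleavage), so the 3'‑OMe, the prenyl group and both stereocenters should be left alone.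

**Compound list**

1 | 5‑methoxyresorcinol (5‑methoxybenzene‑1,3‑diol) | COc1cc(O)cc(O)c1 | starting material
2 | 1‑methoxy‑3,5‑bis(methoxymethoxy)benzene | COCOc1cc(OC)cc(OCOC)c1 | intermediate
3 | prenyl bromide (1‑bromo‑3‑methylbut‑2‑ene) | CC(C)=CCBr | starting material
4 | [4‑methoxy‑2,6‑bis(methoxymethoxy)phenyl]lithium | [Li]c1c(OCOC)cc(OC)cc1OCOC | intermediate (not isolated)
5 | 5‑methoxy‑1,3‑bis(methoxymethoxy)‑2‑(3‑methylbut‑2‑en‑1‑yl)benzene | COCOc1cc(OC)cc(OCOC)c1CC=C(C)C | intermediate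
6 | 4‑bromo‑2‑methoxyphenol | COc1cc(Br)ccc1O | starting material
7 | 4‑bromo‑2‑methoxy‑1‑(methoxymethoxy)benzene | COCOc1ccc(Br)cc1OC | intermediate
8 | [3‑methoxy‑4‑(methoxymethoxy)phenyl]magnesium bromide | COCOc1ccc([Mg]Br)cc1OC | intermediate (not isolated)
9 | methyl (R)‑glycidate (methyl (2R)‑oxirane‑2‑carboxylate) | COC(=O)[C@H]1CO1 | starting material
10 | methyl (2R)‑2‑hydroxy‑3‑[3‑methoxy‑4‑(methoxymethoxy)phenyl]propanoate | COC(=O)[C@H](O)Cc1ccc(OCOC)c(OC)c1 | intermediate
11 | methyl (2R)‑2‑[(tert‑butyldimethylsilyl)oxy]‑3‑[3‑methoxy‑4‑(methoxymethoxy)phenyl]propanoate | COC(=O)[C@H](O[Si](C)(C)C(C)(C)C)Cc1ccc(OCOC)c(OC)c1 | intermediate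
12 | (2R)‑2‑[(tert‑butyldimethylsilyl)oxy]‑N‑methoxy‑3‑[3‑methoxy‑4‑(methoxymethoxy)phenyl]‑N‑methylpropanamide | CON(C)C(=O)[C@H](O[Si](C)(C)C(C)(C)C)Cc1ccc(OCOC)c(OC)c1 | intermediate
13 | [6‑methoxy‑2,4‑bis(methoxymethoxy)‑3‑(3‑methylbut‑2‑en‑1‑yl)phenyl]lithium | [Li]c1c(OC)cc(OCOC)c(CC=C(C)C)c1OCOC | intermediate (not isolated)
14 | (2R)‑2‑[(tert‑butyldimethylsilyl)oxy]‑1‑[6‑methoxy‑2,4‑bis(methoxymethoxy)‑3‑(3‑methylbut‑2‑en‑1‑yl)phenyl]‑3‑[3‑methoxy‑4‑(methoxymethoxy)phenyl]propan‑1‑one | COCOc1c(CC=C(C)C)c(OCOC)cc(OC)c1C(=O)[C@H](O[Si](C)(C)C(C)(C)C)Cc1ccc(OCOC)c(OC)c1 | intermediate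
15 | (2R)‑1‑[2,4‑dihydroxy‑6‑methoxy‑3‑(3‑methylbut‑2‑en‑1‑yl)phenyl]‑2‑hydroxy‑3‑(4‑hydroxy‑3‑methoxyphenyl)propan‑1‑one | COc1cc(O)c(CC=C(C)C)c(O)c1C(=O)[C@H](O)Cc1ccc(O)c(OC)c1 | intermediate
16 | 4‑[(2R)‑3‑[2,4‑dihydroxy‑6‑methoxy‑3‑(3‑methylbut‑2‑en‑1‑yl)phenyl]‑2‑hydroxy‑3‑oxopropylidene]‑2‑methoxycyclohexa‑2,5‑dien‑1‑one (para‑quinone methide, either alkene geometry) | COc1cc(O)c(CC=C(C)C)c(O)c1C(=O)[C@H](O)C=C1C=CC(=O)C(OC)=C1 | intermediate (not isolated)
17 | (2R,3R)‑3,7‑dihydroxy‑2‑(4‑hydroxy‑3‑methoxyphenyl)‑5‑methoxy‑8‑(3‑methylbut‑2‑en‑1‑yl)‑2,3‑dihydro‑4H‑chromen‑4‑one | COc1cc([C@H]2Oc3c(CC=C(C)C)c(O)cc(OC)c3C(=O)[C@@H]2O)ccc1O | intermediate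
18 | (2R,3R)‑3,5,7‑trihydroxy‑2‑(4‑hydroxy‑3‑methoxyphenyl)‑8‑(3‑methylbut‑2‑en‑1‑yl)‑2,3‑dihydro‑4H‑chromen‑4‑one | COc1cc([C@H]2Oc3c(CC=C(C)C)c(O)cc(O)c3C(=O)[C@@H]2O)ccc1O | target

**Step count and risks**

Total step count: 10. Longest linear sequence: 8 steps (6 to 7 to 10 to 11 to 12 to 14 to 15 to 17 to 18; steps 3, 4, 5, 6, 7, 8, 9, 10).

Steps most likely to fail:

1. Step 9 (proposed new method). The quinone methide may tautomerise through the acidic C3–H before the phenol adds, which would erase C3. Phenoxyl radical coupling or oxidative attack on the prenyl phenol may also outrun the ring closure. The fallback uses known chemistry, sets out from 5 and comes back at 17.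
   - Aryllithium 13, made from 5 as in step 7, would be quenched with N‑methoxy‑N‑methylacetamide to give the methyl ketone 1‑[6‑methoxy‑2,4‑bis(methoxymethoxy)‑3‑(3‑methylbut‑2‑en‑1‑yl)phenyl]ethan‑1‑one F1.
   - Claisen–Schmidt condensation of F1 (KOH, EtOH, rt) with 3‑methoxy‑4‑(methoxymethoxy)benzaldehyde F2, made from vanillin with MOMCl and i‑Pr2NEt, would give the (E)‑chalcone F3.
   - Juliá–Colonna epoxidation (poly‑L‑leucine, urea–H2O2, DBU, THF), which gives the (2R,3S) epoxides of simple chalcones, would give the (2R,3S)‑epoxy ketone F4; the prenyl alkene is inert to the nucleophilic oxidant.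
   - Methanolic HCl would then remove the three MOM groups, and the freed ring A hydroxyl would open the epoxide at the benzylic carbon with inversion, the known acid cyclisation of 2'‑hydroxychalcone epoxides to trans dihydroflavonols, to reach 17.

2. Step 7. Acyl transfer from the hindered α‑silyloxy amide to the doubly ortho‑substituted aryllithium may be slow, so that proton transfer or return of 5 competes. The fallback sets out from 11 (and 5) and comes back at 14.
   - Ester 11 would be reduced with i‑Bu2AlH (CH2Cl2, −78 °C) to the aldehyde (2R)‑2‑[(tert‑butyldimethylsilyl)oxy]‑3‑[3‑methoxy‑4‑(methoxymethoxy)phenyl]propanal F5.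
   - Aryllithium 13 would add to this more electrophilic carbonyl at −78 °C to give the secondary alcohol F6 as a mixture of carbinol epimers.
   - Dess–Martin periodinane (NaHCO3‑buffered CH2Cl2) would oxidise F6 to 14; the epimer mixture is of no consequence because the carbinol carbon becomes the ketone.

3. Step 4. The Grignard reagent may add to the ester carbonyl, or bromide may open the epoxide, instead of the copper‑mediated attack at the CH2 terminus. The fallback sets out from Grignard reagent 8 and comes back at 12.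
   - CuI‑catalysed opening of commercial benzyl (R)‑glycidyl ether (c1ccccc1COC[C@H]1CO1), which has no ester, by 8 would give (2R)‑1‑(benzyloxy)‑3‑[3‑methoxy‑4‑(methoxymethoxy)phenyl]propan‑2‑ol F7.
   - TBSCl and imidazole would give its tert‑butyldimethylsilyl ether F8.
   - Hydrogenolysis (H2, Pd/C, EtOAc) would give (2R)‑2‑[(tert‑butyldimethylsilyl)oxy]‑3‑[3‑methoxy‑4‑(methoxymethoxy)phenyl]propan‑1‑ol F9.
   - Oxidation with TEMPO and PhI(OAc)2 in aqueous MeCN would give (2R)‑2‑[(tert‑butyldimethylsilyl)oxy]‑3‑[3‑methoxy‑4‑(methoxymethoxy)phenyl]propanoic acid F10.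
   - Amide coupling with MeNHOMe·HCl (EDC·HCl, HOBt, i‑Pr2NEt) would give 12.

**Further compounds**

F1 | step 9 | 1‑[6‑methoxy‑2,4‑bis(methoxymethoxy)‑3‑(3‑methylbut‑2‑en‑1‑yl)phenyl]ethan‑1‑one | COCOc1c(CC=C(C)C)c(OCOC)cc(OC)c1C(C)=O
F2 | step 9 | 3‑methoxy‑4‑(methoxymethoxy)benzaldehyde | COCOc1ccc(C=O)cc1OC
F3 | step 9 | (E)‑1‑[6‑methoxy‑2,4‑bis(methoxymethoxy)‑3‑(3‑methylbut‑2‑en‑1‑yl)phenyl]‑3‑[3‑methoxy‑4‑(methoxymethoxy)phenyl]prop‑2‑en‑1‑one | COCOc1c(CC=C(C)C)c(OCOC)cc(OC)c1C(=O)/C=C/c1ccc(OCOC)c(OC)c1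
F4 | step 9 | [(2R,3S)‑3‑[3‑methoxy‑4‑(methoxymethoxy)phenyl]oxiran‑2‑yl][6‑methoxy‑2,4‑bis(methoxymethoxy)‑3‑(3‑methylbut‑2‑en‑1‑yl)phenyl]methanone | COCOc1c(CC=C(C)C)c(OCOC)cc(OC)c1C(=O)[C@@H]1O[C@H]1c1ccc(OCOC)c(OC)c1
F5 | step 7 | (2R)‑2‑[(tert‑butyldimethylsilyl)oxy]‑3‑[3‑methoxy‑4‑(methoxymethoxy)phenyl]propanal | O=C[C@H](O[Si](C)(C)C(C)(C)C)Cc1ccc(OCOC)c(OC)c1
F6 | step 7 | (2R)‑2‑[(tert‑butyldimethylsilyl)oxy]‑1‑[6‑methoxy‑2,4‑bis(methoxymethoxy)‑3‑(3‑methylbut‑2‑en‑1‑yl)phenyl]‑3‑[3‑methoxy‑4‑(methoxymethoxy)phenyl]propan‑1‑ol (both C1 epimers) | COCOc1c(CC=C(C)C)c(OCOC)cc(OC)c1C(O)[C@H](O[Si](C)(C)C(C)(C)C)Cc1ccc(OCOC)c(OC)c1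
F7 | step 4 | (2R)‑1‑(benzyloxy)‑3‑[3‑methoxy‑4‑(methoxymethoxy)phenyl]propan‑2‑ol | COCOc1ccc(C[C@@H](O)COCc2ccccc2)cc1OC
F8 | step 4 | tert‑butyldimethylsilyl ether of F7 | COCOc1ccc(C[C@@H](O[Si](C)(C)C(C)(C)C)COCc2ccccc2)cc1OC
F9 | step 4 | (2R)‑2‑[(tert‑butyldimethylsilyl)oxy]‑3‑[3‑methoxy‑4‑(methoxymethoxy)phenyl]propan‑1‑ol | OC[C@H](O[Si](C)(C)C(C)(C)C)Cc1ccc(OCOC)c(OC)c1
F10 | step 4 | (2R)‑2‑[(tert‑butyldimethylsilyl)oxy]‑3‑[3‑methoxy‑4‑(methoxymethoxy)phenyl]propanoic acid | OC(=O)[C@H](O[Si](C)(C)C(C)(C)C)Cc1ccc(OCOC)c(OC)c1
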